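All runs stem from a simulated flask with made-up constants, noise included.

**Reading time.** The time of reading is the question for this flask: in the noon and dawn runs target climbs and then sinks, so you hold two times against each other, the time of its peak and the 6.0 h allowed.

| setting | winter | noon | dawn | flask |
|---|---|---|---|---|
| substrate | 0.037 M (fed, over 10 min) | 0.083 M (fed, over 10 min) | 0.055 M (fed, over 10 min) | 0.055 M (fed, over 10 min) |
| reagent in the second phase | 1.2 equiv | 1.2 equiv | 1.8 equiv | 1.20 equiv |
| remark | run made earlier; the fed solution adds 0.20 times the starting volume | run made earlier; the fed solution adds 0.20 times the starting volume | run made earlier; the fed solution adds 0.20 times the starting volume | the fed solution adds 0.20 times the starting volume |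
| time |  |  |  | 6.0 h |
| volume of the second phase over the first |  |  |  | 1.0 |

| winter: time / h | winter: target / % | noon: time / h | noon: target / % | dawn: time / h | dawn: target / % |
|---|---|---|---|---|---|
| 0.333 | 16.1 | 0.333 | 22.0 | 0.333 | 23.0 |
| 0.667 | 23.2 | 0.667 | 24.4 | 0.667 | 24.3 |
| 1.00 | 24.2 | 1.00 | 24.4 | 1.00 | 23.1 |
| 2.00 | 24.6 | 2.00 | 23.6 | 2.00 | 19.7 |
| 4.00 | 24.4 | 4.00 | 22.6 | 4.00 | 14.5 |

(each reading ± 0.5 percentage points)

- amounts are per litre of the starting volume; all of the dose is in the solution fed
- in the second phase: reagent in the second phase; everything else is in the first
- charges count per volume of the first phase; a concentration in a rate is the amount of a species over the volume of its own phase; every rate counts per litre of the first phase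
- the earlier runs hold the two phases in the same ratio of volumes as the flask asked about

* when, up to 6.0 h, the flask holds most target
* the amount of target, in percent of the substrate charged, at that time

**Second-order clock.** Winter and noon share 1.2 equiv of reagent in the second phase and differ in charge. If every step is bimolecular and you neglect the feed of 10 min, then at fixed equivalents and volume ratio every rate per molecule grows in proportion to the charge, and charge times peak time stays constant. Noon's equal highest readings stand at 0.667 h and 1.00 h, so I read its peak near 0.834 h, which gives 249 M·s, the clock. It puts winter's peak at 1.87 h, and winter's highest reading stands at 2.00 h. For the flask, at the same 1.20 equiv, my reckoning is 1.26 h, which is 0.210 of the allowed time, so my reckoned peak lies inside it.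

**The forecast.** The forecast gives 1 h and 24.5%, on the ground of “Balancing the formation tail against this loss”; my clock sets the peak later.

**The result.** The flask peaks at 1.32 h with 25.0%, which is 1.05 times the clock's time.

    reagent in the reaction phase ⇌ reagent in the second phase, rate k1*([reagent in the reaction phase] - [reagent in the second phase]/K1) per volume of the first phase (partition coefficient = 0.680, kL = 0.0170 s⁻¹)
    substrate + reagent in the reaction phase → target (k = 0.0210 M⁻¹ s⁻¹)
    reagent in the reaction phase + target → over-reaction product (k = 0.0330 M⁻¹ s⁻¹)
    target ⇌ isomer of the product (K = 0.330, k = 0.00250 s⁻¹)
    reagent in the reaction phase ⇌ dormant form (K = 1.60, k = 4.10 × 10⁻⁴ s⁻¹)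

**Same clock.** Target and isomer of the product relax towards each other with a half-life of 1.15 min by that step alone, both ways together, far shorter than the 6.0 h allowed, and at its best time the flask holds 8.25% of isomer of the product beside 25.0% of target. A neighbouring flask charged with 0.014 M of substrate has a clock time of 4.94 h, shorter than the time allowed, and at 6.00 h it holds 25.3% of target and 37.6% of substrate, against 39.4% of substrate in the flask at its best time.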